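The benzene ring of the coumarin (ring A: C4a, C5, C6, C7, C8, C8a) is built late, by disconnecting its C8–C8a and C6–C7 bonds. A symmetric bicyclic bis-pyranone, two 2-pyranones sharing one C=C bond, takes up a chiral methyl ynol ether across one ring and expels CO2. That single operation closes and aromatises ring A, puts the methoxy group on C7 and the side chain on C8 (the carbon flanked by C7 and the oxygen-bearing C8a), and leaves the second pyranone as the lactone ring. The alkyne already carries the (R)-senecioyloxy carbon and a silyl-protected carbinol, which is oxidised to the isopropyl ketone at the end.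

Key step: step 8

Remark: methyl (S)-2-hydroxy-3-methylbutanoate is taken as a commercial material; its carbinol carbon only steers the neighbouring centre and is oxidised at the end, so the single stereocentre of the target (R, the carbon bearing the senecioate) stems from the acetylide addition.

Step 1
Reactants: 1 glutaconic acid
Product: 2 glutaconic anhydride (2H-pyran-2,6(3H)-dione)
Conditions: Ac2O (1.5 equiv), 80 °C, short heating; evaporate, recrystallise
Reagents that add atoms: none
Why: Anhydride formation by cyclodehydration with Ac2O is standard for 1,5-diacids, and the mobile three-carbon tautomerism of the glutaconic system lets the trans acid reach the cis geometry that the six-membered ring demands.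

Step 2
Reactants: 2 glutaconic anhydride
Product: 4 6-hydroxy-2-oxo-2H-pyran-5-carbaldehyde, via 3-(ethoxymethylene)-2H-pyran-2,6(3H)-dione 3 (not isolated)
Conditions: HC(OEt)3, Ac2O, 90 °C; evaporate; then H2O (1.1 equiv), MeCN, 0 °C
Reagents that add atoms: triethyl orthoformate, CCOC(OCC)OCC; water, O
Why: Orthoformate condensation at the doubly activated CH2 of a cyclic anhydride (the way alkoxymethylene derivatives of malonates, Meldrum's acid and homophthalic anhydride are made) followed by addition–elimination hydrolysis of the highly electrophilic enol ether carbon should give the strongly acidic, internally hydrogen-bonded formyl enol, with Ac2O scavenging the ethanol that would otherwise open the anhydride.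

Step 3
Reactants: 4 6-hydroxy-2-oxo-2H-pyran-5-carbaldehyde
Product: 6 2H,7H-pyrano[2,3-b]pyran-2,7-dione, via 5-formyl-2-oxo-2H-pyran-6-yl (triphenylphosphoranylidene)acetate 5 (not isolated)
Conditions: Ph3P=C=C=O (1.05 equiv), dry toluene, 20 to 70 °C
Reagents that add atoms: (triphenylphosphoranylidene)ketene, O=C=C=P(c1ccccc1)(c1ccccc1)c1ccccc1
Why: Domino addition–intramolecular Wittig olefination, the reaction that turns salicylaldehydes into coumarins with the same reagent: the acidic enol OH of 4 adds across the C=C of the cumulated ylide to give ester ylide 5, whose carbanion then olefinates the adjacent formyl group, the six-membered ring enforcing the cis alkene under neutral, water-free conditions that the acyl-donor product should tolerate.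

Step 4
Reactants: 7 methyl (S)-2-hydroxy-3-methylbutanoate
Product: 8 methyl (S)-3-methyl-2-(triethylsilyloxy)butanoate
Conditions: Et3SiCl, imidazole, DMF, 0 °C to rt
Reagents that add atoms: chlorotriethylsilane, CC[Si](Cl)(CC)CC
Why: Silyl ether formation from a secondary alcohol with Et3SiCl and imidazole does not touch the stereocentre, and the triethylsilyl group is kept because it can be removed later under buffered acidic fluoride.

Step 5
Reactants: 8 methyl (S)-3-methyl-2-(triethylsilyloxy)butanoate
Product: 9 (S)-3-methyl-2-(triethylsilyloxy)butanal
Conditions: i-Bu2AlH (1.1 equiv), CH2Cl2, −78 °C; aq. KNaC4H4O6 (tartrate) work-up; used crude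
Reagents that add atoms: none
Why: Partial reduction of an ester to the aldehyde with i-Bu2AlH at −78 °C works reliably for α-silyloxy esters because the tetrahedral aluminium acetal survives until work-up, and the aldehyde is used at once so that its α-centre does not epimerise.

Step 6
Reactants: 9 (S)-3-methyl-2-(triethylsilyloxy)butanal; 10 chloroacetaldehyde dimethyl acetal
Product: 12 (3R,4S)-1-methoxy-5-methyl-4-(triethylsilyloxy)hex-1-yn-3-ol, via lithium methoxyacetylide 11 (not isolated)
Conditions: 10, LiNEt2 (3 equiv per 10, from n-BuLi and Et2NH), THF, 0 °C; then 9, −78 °C; cold H2O quench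
Reagents that add atoms: none
Why: Acetylide 1,2-addition to an α-silyloxy aldehyde: the chloroacetal is converted by LiNEt2 (two eliminations and a deprotonation) into lithium methoxyacetylide, which should attack the carbonyl anti to the C–OSi bond (polar Felkin–Anh model) and so set C3 as R (3,4-anti), the minor syn epimer being removed by chromatography on base-washed silica.

Step 7
Reactants: 12 (3R,4S)-1-methoxy-5-methyl-4-(triethylsilyloxy)hex-1-yn-3-ol; 13 3-methylbut-2-enoyl chloride
Product: 14 (3R,4S)-1-methoxy-5-methyl-4-(triethylsilyloxy)hex-1-yn-3-yl 3-methylbut-2-enoate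
Conditions: pyridine, 4-(dimethylamino)pyridine (catalytic), CH2Cl2, 0 °C
Reagents that add atoms: none
Why: Pyridine/4-(dimethylamino)pyridine-mediated acylation of the secondary propargylic alcohol with an acyl chloride occurs at oxygen with retention at C3, pyridine being preferred to a trialkylamine so that the senecioyl group is not deconjugated through its vinylketene and the acid-labile ynol ether stays buffered.

Step 8
Reactants: 6 2H,7H-pyrano[2,3-b]pyran-2,7-dione; 14 (3R,4S)-1-methoxy-5-methyl-4-(triethylsilyloxy)hex-1-yn-3-yl 3-methylbut-2-enoate
Product: 16 (1R,2S)-1-(7-methoxy-2-oxo-2H-chromen-8-yl)-3-methyl-2-(triethylsilyloxy)butyl 3-methylbut-2-enoate, via bridged bicyclic lactone adduct 15 (not isolated)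
Conditions: 6 (2 equiv), PhCl, 80–100 °C, sealed tube
Reagents that add atoms: none
Why: Proposed new method: the electron-rich ynol ether 14 and one electron-poor 2-pyranone ring of 6 should combine in a polarised, inverse-electron-demand [4+2] cycloaddition across C3 and C8a of 6 to give the bridged lactone 15, which loses CO2 by retro-[4+2] at the reaction temperature; the closest known reaction type is the Diels–Alder/decarboxylation of acceptor-substituted 2-pyranones with alkoxyalkynes and ynamines to give arenes, whereas a pyranone whose C5=C6 bond is shared with a second pyranone has not been used as the diene. Ring A is closed by intermolecular cycloaddition, both new σ-bonds (C8–C8a and C6–C7 in coumarin numbering) being made in the same event, and it becomes aromatic by cycloreversion, not by an oxidation. No stereocentre is created in 16: the two bridgehead centres of 15 arise on either face of the flat diene and vanish with CO2, and C1' and C2' of the side chain never become sp2 or acidic during the step. The step needs regioselectivity, which the polarity of both partners should secure: the β-carbon of the ynol ether (the one carrying the side chain) is its nucleophilic end and should bond to C8a, the diene terminus that bears two oxygens and is δ to both lactone carbonyls, which leaves the methoxy carbon to bond to C3 (the future C6). The two pyranone rings of 6 are equivalent, so no choice between them is needed, a second addition is not expected once the remaining lactone is part of an aromatic coumarin, an O-methyl group offers no β-hydrogen for the thermal ketene-forming fragmentation of higher alkyl ynol ethers, and the enoate of the senecioate is too electron-poor to compete as a dienophile.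

Step 9
Reactants: 16 (1R,2S)-1-(7-methoxy-2-oxo-2H-chromen-8-yl)-3-methyl-2-(triethylsilyloxy)butyl 3-methylbut-2-enoate
Product: 17 (1R,2S)-2-hydroxy-1-(7-methoxy-2-oxo-2H-chromen-8-yl)-3-methylbutyl 3-methylbut-2-enoate
Conditions: HF·pyridine, pyridine, THF, 0 °C
Reagents that add atoms: none
Why: Fluoride-induced desilylation of the triethylsilyl ether with pyridine-buffered HF·pyridine is mild and slightly acidic, conditions under which the coumarin lactone and the ester survive and 1,2-acyl shift to the freed hydroxyl is slow, the alcohol being oxidised without storage.

Step 10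
Reactants: 17 (1R,2S)-2-hydroxy-1-(7-methoxy-2-oxo-2H-chromen-8-yl)-3-methylbutyl 3-methylbut-2-enoate
Product: 18 (R)-1-(7-methoxy-2-oxo-2H-chromen-8-yl)-3-methyl-2-oxobutyl 3-methylbut-2-enoate
Conditions: Dess–Martin periodinane, CH2Cl2, 0 °C to rt
Reagents that add atoms: none
Why: Dess–Martin oxidation converts the secondary alcohol into the isopropyl ketone at room temperature without base, so the R centre, now benzylic and α to a ketone, should not enolise; the stereocentre that steered the acetylide addition is erased here as planned.

Compound list
1 | glutaconic acid ((E)-pent-2-enedioic acid) | OC(=O)C/C=C/C(=O)O | starting material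
2 | glutaconic anhydride (2H-pyran-2,6(3H)-dione) | O=C1CC=CC(=O)O1 | intermediate
3 | 3-(ethoxymethylene)-2H-pyran-2,6(3H)-dione (either alkene geometry; not isolated) | CCOC=C1C=CC(=O)OC1=O | intermediate
4 | 6-hydroxy-2-oxo-2H-pyran-5-carbaldehyde (enol form of 3-formylglutaconic anhydride) | O=CC1=C(O)OC(=O)C=C1 | intermediate
5 | 5-formyl-2-oxo-2H-pyran-6-yl (triphenylphosphoranylidene)acetate (not isolated) | O=CC1=C(OC(=O)C=P(c2ccccc2)(c2ccccc2)c2ccccc2)OC(=O)C=C1 | intermediate
6 | 2H,7H-pyrano[2,3-b]pyran-2,7-dione | O=C1C=CC2=C(O1)OC(=O)C=C2 | intermediate
7 | methyl (S)-2-hydroxy-3-methylbutanoate | CC(C)[C@H](O)C(=O)OC | starting material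
8 | methyl (S)-3-methyl-2-(triethylsilyloxy)butanoate | CC(C)[C@H](O[Si](CC)(CC)CC)C(=O)OC | intermediate
9 | (S)-3-methyl-2-(triethylsilyloxy)butanal | CC(C)[C@H](O[Si](CC)(CC)CC)C=O | intermediate
10 | chloroacetaldehyde dimethyl acetal (2-chloro-1,1-dimethoxyethane) | COC(CCl)OC | starting material
11 | lithium methoxyacetylide (not isolated) | [Li]C#COC | intermediate
12 | (3R,4S)-1-methoxy-5-methyl-4-(triethylsilyloxy)hex-1-yn-3-ol | COC#C[C@@H](O)[C@@H](O[Si](CC)(CC)CC)C(C)C | intermediate
13 | 3-methylbut-2-enoyl chloride | CC(C)=CC(=O)Cl | starting material
14 | (3R,4S)-1-methoxy-5-methyl-4-(triethylsilyloxy)hex-1-yn-3-yl 3-methylbut-2-enoate | COC#C[C@@H](OC(=O)C=C(C)C)[C@@H](O[Si](CC)(CC)CC)C(C)C | intermediate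
15 | bridged bicyclic lactone adduct (not isolated): 2-oxabicyclo[2.2.2]octa-5,7-dien-3-one in which bridgehead C1 (former C8a of 6) carries O2 and the ring oxygen of the intact pyranone fused at C1–C6, C7 carries the (1R,2S) side chain, C8 carries OMe and bridgehead C4 is CH; both bridgehead epimers | COC1=C([C@@H](OC(=O)C=C(C)C)[C@@H](O[Si](CC)(CC)CC)C(C)C)C23OC(=O)C1C=C2C=CC(=O)O3 | intermediate
16 | (1R,2S)-1-(7-methoxy-2-oxo-2H-chromen-8-yl)-3-methyl-2-(triethylsilyloxy)butyl 3-methylbut-2-enoate | COc1ccc2ccc(=O)oc2c1[C@@H](OC(=O)C=C(C)C)[C@@H](O[Si](CC)(CC)CC)C(C)C | intermediate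
17 | (1R,2S)-2-hydroxy-1-(7-methoxy-2-oxo-2H-chromen-8-yl)-3-methylbutyl 3-methylbut-2-enoate | COc1ccc2ccc(=O)oc2c1[C@@H](OC(=O)C=C(C)C)[C@@H](O)C(C)C | intermediate
18 | (R)-1-(7-methoxy-2-oxo-2H-chromen-8-yl)-3-methyl-2-oxobutyl 3-methylbut-2-enoate | COc1ccc2ccc(=O)oc2c1[C@@H](OC(=O)C=C(C)C)C(=O)C(C)C | target

Total step count: 10
Longest linear sequence: 7 steps (steps 4 to 10, from 7); the bis-pyranone branch (steps 1 to 3) joins at step 8.

Steps most likely to fail

1. Step 8 (Proposed new method). The ynol ether may decompose by ionisation of its propargylic ester or by hydration faster than it adds to the diene. Bond formation may also begin at C4 of 6 (Michael or [2+2] manifold) instead of at C8a, so that no arene is formed. The fallback uses known chemistry, gives up ring construction and forms the C8–C1' bond on an intact coumarin; it sets out from aldehyde 9 and comes back at 16. Commercial 7-hydroxycoumarin is iodinated at C8 (I2, KI, aqueous NH3) to 7-hydroxy-8-iodo-2H-chromen-2-one F1 and O-methylated (MeI, K2CO3, acetone) to 8-iodo-7-methoxy-2H-chromen-2-one F2. Nozaki–Hiyama–Kishi coupling of F2 with 9 (CrCl2 in excess, NiCl2 catalytic, DMF, rt), which tolerates the lactone, should give (1R,2S)-1-(7-methoxy-2-oxo-2H-chromen-8-yl)-3-methyl-2-(triethylsilyloxy)butan-1-ol F3 under Felkin–Anh control after separation of the epimer. Acylation of F3 with 13 (pyridine, 4-(dimethylamino)pyridine) then gives 16.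

2. Step 3. Intermolecular acyl transfer from the activated ester ylide, or from the product (itself a double enol ester), may outrun ring closure and lead to oligomers. Adventitious water may also open the anhydride-type ring of 4. The fallback sets out from 2 and comes back at 6, bypassing 3, 4 and 5. It is a Pechmann condensation, the acid-mediated annulation that converts phenols and enolised hydroxypyranones into fused 2-pyranones. Anhydride 2 and malic acid are warmed in concentrated H2SO4; malic acid loses CO and water to give 3-oxopropanoic acid F4, which condenses at C3 of 2, and the resulting acrylic acid closes onto the enol oxygen in the dehydrating medium. The neutral bis-lactone is isolated by pouring onto ice and rapid extraction.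

3. Step 6. Facial selectivity may be poor if lithium chelation competes with the Felkin–Anh mode, and the silyl group may migrate between the vicinal oxygens in the alkoxide. The fallback removes the dependence on the selectivity of the addition; it sets out from 9 and comes back at 14. The addition is run as before and both epimers are collected. The anti epimer 12 is acylated with retention as in step 7. The syn epimer, (3S,4S)-1-methoxy-5-methyl-4-(triethylsilyloxy)hex-1-yn-3-ol F5, is esterified with inversion at C3 under Mitsunobu conditions (3-methylbut-2-enoic acid, PPh3, diisopropyl azodicarboxylate, toluene, 0 °C). Both epimers thus converge on 14.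

Further compounds
F1 | step 8 | 7-hydroxy-8-iodo-2H-chromen-2-one | Oc1ccc2ccc(=O)oc2c1I
F2 | step 8 | 8-iodo-7-methoxy-2H-chromen-2-one | COc1ccc2ccc(=O)oc2c1I
F3 | step 8 | (1R,2S)-1-(7-methoxy-2-oxo-2H-chromen-8-yl)-3-methyl-2-(triethylsilyloxy)butan-1-ol | COc1ccc2ccc(=O)oc2c1[C@@H](O)[C@@H](O[Si](CC)(CC)CC)C(C)C
F4 | step 3 | 3-oxopropanoic acid | O=CCC(=O)O
F5 | step 6 | (3S,4S)-1-methoxy-5-methyl-4-(triethylsilyloxy)hex-1-yn-3-ol | COC#C[C@H](O)[C@@H](O[Si](CC)(CC)CC)C(C)C
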